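**Retrosynthetic overview** (daucane numbering: C1 = quaternary C–Me, C4 = C(OH)iPr, C5 = ring-fusion CH, C6 = CH–O, C8=C9 = ring alkene)
1. Fertidin (20) ⇒ jaeschkeanadiol (18) + 4-methoxybenzoyl chloride, by acylation of the only secondary OH.
2. The seven-membered ring is formed last by RCM (C8=C9) of diene 17. C6 comes from chelation-controlled methallylation of β-hydroxy aldehyde 15.
3. Aldehyde 15 ⇐ Tamao oxidation of siloxane 13, made by the proposed new Si-tethered radical carbo-allylation of 11. This forms C5–C6 and C1–C10 and sets C5 and quaternary C1 from C4.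
4. The five-membered ring is formed first: cyclopentenol 9 by RCM of dienol 8. C4 is set by Sharpless epoxidation of (E)-allylic alcohol 5 followed by reductive epoxide opening; 5 comes from β-keto ester 1.

Assumption: the ~90–95% ee expected from the Sharpless step is upgraded to a single enantiomer by recrystallising diol 18 or ester 20; all numbered starting materials are taken as catalogue compounds.

---

**Step 1**
Reactants: 1, ethyl 4-methyl-3-oxopentanoate
Product: 2, ethyl (2Z)-4-methyl-3-(trifluoromethylsulfonyloxy)pent-2-enoate (OTf cis to CO2Et)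
Conditions: Tf2O, sat. aq. LiOH, hexanes, 5 °C
Reagents that add atoms: triflic anhydride, FC(F)(F)S(=O)(=O)OS(=O)(=O)C(F)(F)F
Why: O-triflation of the chelated (Z)-lithium enolate of a β-keto ester gives the (Z)-enol triflate, which fixes the alkene geometry used later.

**Step 2**
Reactants: 2; 3, 4-bromo-2-methylbut-1-ene (as its Grignard reagent)
Product: 4, ethyl (2E)-6-methyl-3-(propan-2-yl)hepta-2,6-dienoate (new chain cis to CO2Et, iPr trans)
Conditions: 3, Mg, THF; then 2, Fe(acac)3 (5 mol%), THF/NMP, −30 °C
Reagents that add atoms: 3, C=C(C)CCBr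
Why: Iron-catalysed Kumada-type coupling of alkenyl triflates with primary alkyl Grignards proceeds with retention of geometry and tolerates the ester at low temperature.

**Step 3**
Reactants: 4
Product: 5, (2E)-6-methyl-3-(propan-2-yl)hepta-2,6-dien-1-ol
Conditions: DIBAL-H (2.2 equiv), CH2Cl2, −78 → 0 °C
Reagents that add atoms: none
Why: DIBAL-H 1,2-reduction of the enoate gives the allylic alcohol without touching either alkene or the geometry.

**Step 4**
Reactants: 5
Product: 6, [(2R,3R)-3-(3-methylbut-3-en-1-yl)-3-(propan-2-yl)oxiran-2-yl]methanol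
Conditions: Ti(OiPr)4 (10 mol%), D-(−)-DET (12 mol%), TBHP, 4 Å MS, CH2Cl2, −20 °C
Reagents that add atoms: tert-butyl hydroperoxide, CC(C)(C)OO
Why: Sharpless asymmetric epoxidation; D-(−)-DET delivers oxygen to the face that makes the epoxide C3 (the future C4) R, and the remote 1,1-disubstituted alkene is inert because it is not an allylic alcohol.

**Step 5**
Reactants: 6
Product: 7, (2S,3R)-2-(iodomethyl)-3-(3-methylbut-3-en-1-yl)-3-(propan-2-yl)oxirane
Conditions: I2, PPh3, imidazole, CH2Cl2, 0 °C
Reagents that add atoms: iodine, II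
Why: Appel-type (Garegg–Samuelsson) iodination of the primary alcohol under neutral conditions leaves the epoxide and both stereocentres untouched (the C2 descriptor changes only through CIP priority).

**Step 6**
Reactants: 7
Product: 8, (3R)-6-methyl-3-(propan-2-yl)hepta-1,6-dien-3-ol
Conditions: Zn dust, EtOH, reflux
Reagents that add atoms: none
Why: Zinc-mediated reductive β-elimination opens the epoxy iodide to the tertiary vinyl carbinol; the C3–O bond is never broken, so the R configuration is retained.

**Step 7**
Reactants: 8
Product: 9, (1R)-3-methyl-1-(propan-2-yl)cyclopent-2-en-1-ol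
Conditions: Grubbs II (2 mol%), CH2Cl2 (0.05 M), 40 °C
Reagents that add atoms: none
Why: Ring-closing metathesis of a vinyl/1,1-disubstituted diene gives the unstrained trisubstituted cyclopentene; the tertiary allylic OH is tolerated and the stereocentre is not involved.

**Step 8**
Reactants: 9; 10, (bromomethyl)chlorodimethylsilane
Product: 11, (bromomethyl)dimethyl{[(1R)-3-methyl-1-(propan-2-yl)cyclopent-2-en-1-yl]oxy}silane
Conditions: 10, Et3N, DMAP (cat.), CH2Cl2, 0 °C → rt
Reagents that add atoms: 10, C[Si](C)(Cl)CBr
Why: O-silylation of the tertiary alcohol with a small chlorosilane installs the Nishiyama–Stork radical tether on the β-oxygen of C4.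

**Step 9 (proposed new transformation)**
Reactants: 11; 12, allyltributylstannane
Product: 13, (3aR,4R,6aR)-2,2,4-trimethyl-6a-(propan-2-yl)-4-(prop-2-en-1-yl)hexahydro-2H-cyclopenta[d][1,2]oxasilole (oxasilolane cis-fused on the β face through C4–O and C5–CH2; C1 carries Me β and allyl α)
Conditions: 12 (2.5 equiv), AIBN (0.2 equiv, portionwise), PhH (0.05 M), 80 °C
Reagents that add atoms: 12, C=CC[Sn](CCCC)(CCCC)CCCC
Why: Proposed new method: Si-tethered radical carbo-allylation of a trisubstituted alkene. Bu3Sn• abstracts Br to give the α-silylmethyl radical, which adds 5-exo-trig to the alkene CH (C5) and must do so syn to the C4–O tether (C5–C6 β, H α). The resulting tertiary C1 radical is captured by allylSnBu3 (SH2′, releasing the Bu3Sn• chain carrier) on the convex face anti to the new ring, giving the quaternary centre with allyl α and Me β. No tin hydride is present, so no reduction competes, and unimolecular cyclisation should outrun direct allylation at ≤0.1 M stannane. The closest known reactions are the Nishiyama–Stork (bromomethyl)silyl ether cyclisation and the Keck radical allylation (Stork-type cyclisation–trapping cascades).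

**Step 10**
Reactants: 13
Product: 14, (1R,2S,3R)-2-(hydroxymethyl)-3-methyl-1-(propan-2-yl)-3-(prop-2-en-1-yl)cyclopentan-1-ol
Conditions: KF, KHCO3, 30% H2O2, THF/MeOH, 50 °C
Reagents that add atoms: hydrogen peroxide, OO
Why: Tamao–Fleming oxidation converts the alkoxysilane C–Si bond into C6–OH and frees the C4–OH; the terminal alkene is inert and fluoride also removes tin residues.

**Step 11**
Reactants: 14
Product: 15, (1R,2R,5R)-2-hydroxy-5-methyl-2-(propan-2-yl)-5-(prop-2-en-1-yl)cyclopentane-1-carbaldehyde
Conditions: TEMPO (10 mol%), PhI(OAc)2, CH2Cl2, rt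
Reagents that add atoms: none
Why: TEMPO/PhI(OAc)2 oxidises only the primary alcohol (the tertiary OH cannot oxidise); C5 is now α to CHO, but the required epimer (CHO cis to OH and Me, trans to iPr and allyl) is also the thermodynamic one.

**Step 12**
Reactants: 15; 16, 3-bromo-2-methylprop-1-ene
Product: 17, (1R,2S,3R)-2-[(1S)-1-hydroxy-3-methylbut-3-en-1-yl]-3-methyl-1-(propan-2-yl)-3-(prop-2-en-1-yl)cyclopentan-1-ol
Conditions: 16, In powder, THF/H2O (1:1), rt
Reagents that add atoms: 16, C=C(C)CBr
Why: Indium-mediated Barbier methallylation under chelation control; the metal bridges C4–OH and C6=O, and the nucleophile attacks the carbonyl face anti to quaternary C1 (the other face is covered by the C1 β-methyl), giving (6S) without strongly basic conditions that could cause retro-aldol.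

**Step 13**
Reactants: 17
Product: 18, jaeschkeanadiol, (3R,3aS,4S,8aR)-6,8a-dimethyl-3-(propan-2-yl)-1,2,3,3a,4,5,8,8a-octahydroazulene-3,4-diol
Conditions: Grubbs II (5 mol%), CH2Cl2 (5 mM), 40 °C
Reagents that add atoms: none
Why: Ring-closing metathesis of the allyl and 2-methylallyl groups forms the trisubstituted C8=C9 cycloheptene; because the two arms are trans on the cyclopentane (allyl α at C1, side chain β at C5), the trans-fused hydroazulene results, and the free diol is tolerated.

**Step 14**
Reactants: 18; 19, 4-methoxybenzoyl chloride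
Product: 20, fertidin (target)
Conditions: 19, pyridine, DMAP, CH2Cl2, 0 °C → rt
Reagents that add atoms: 19, COc1ccc(C(Cl)=O)cc1
Why: DMAP-catalysed acylation is selective for the secondary C6–OH because the tertiary C4–OH does not acylate under these conditions; no stereocentre is touched.

---

**Compound list**
1 | ethyl 4-methyl-3-oxopentanoate | CCOC(=O)CC(=O)C(C)C | starting material
2 | ethyl (2Z)-4-methyl-3-(trifluoromethylsulfonyloxy)pent-2-enoate | CCOC(=O)/C=C(\OS(=O)(=O)C(F)(F)F)C(C)C | intermediate
3 | 4-bromo-2-methylbut-1-ene | C=C(C)CCBr | starting material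
4 | ethyl (2E)-6-methyl-3-(propan-2-yl)hepta-2,6-dienoate | CCOC(=O)/C=C(/C(C)C)CCC(C)=C | intermediate
5 | (2E)-6-methyl-3-(propan-2-yl)hepta-2,6-dien-1-ol | OC/C=C(/C(C)C)CCC(C)=C | intermediate
6 | [(2R,3R)-3-(3-methylbut-3-en-1-yl)-3-(propan-2-yl)oxiran-2-yl]methanol | C=C(C)CC[C@]1([C@H](O1)CO)C(C)C | intermediate
7 | (2S,3R)-2-(iodomethyl)-3-(3-methylbut-3-en-1-yl)-3-(propan-2-yl)oxirane | C=C(C)CC[C@]1([C@H](O1)CI)C(C)C | intermediate
8 | (3R)-6-methyl-3-(propan-2-yl)hepta-1,6-dien-3-ol | C=C[C@](O)(C(C)C)CCC(C)=C | intermediate
9 | (1R)-3-methyl-1-(propan-2-yl)cyclopent-2-en-1-ol | CC1=C[C@](O)(C(C)C)CC1 | intermediate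
10 | (bromomethyl)chlorodimethylsilane | C[Si](C)(Cl)CBr | starting material
11 | (bromomethyl)dimethyl{[(1R)-3-methyl-1-(propan-2-yl)cyclopent-2-en-1-yl]oxy}silane | CC1=C[C@](O[Si](C)(C)CBr)(C(C)C)CC1 | intermediate
12 | allyltributylstannane | C=CC[Sn](CCCC)(CCCC)CCCC | starting material
13 | (3aR,4R,6aR)-2,2,4-trimethyl-6a-(propan-2-yl)-4-(prop-2-en-1-yl)hexahydro-2H-cyclopenta[d][1,2]oxasilole | C=CC[C@@]1(C)CC[C@]2(C(C)C)O[Si](C)(C)C[C@H]12 | intermediate
14 | (1R,2S,3R)-2-(hydroxymethyl)-3-methyl-1-(propan-2-yl)-3-(prop-2-en-1-yl)cyclopentan-1-ol | C=CC[C@@]1(C)CC[C@@](O)(C(C)C)[C@@H]1CO | intermediate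
15 | (1R,2R,5R)-2-hydroxy-5-methyl-2-(propan-2-yl)-5-(prop-2-en-1-yl)cyclopentane-1-carbaldehyde | C=CC[C@@]1(C)CC[C@@](O)(C(C)C)[C@@H]1C=O | intermediate
16 | 3-bromo-2-methylprop-1-ene | C=C(C)CBr | starting material
17 | (1R,2S,3R)-2-[(1S)-1-hydroxy-3-methylbut-3-en-1-yl]-3-methyl-1-(propan-2-yl)-3-(prop-2-en-1-yl)cyclopentan-1-ol | C=CC[C@@]1(C)CC[C@@](O)(C(C)C)[C@@H]1[C@@H](O)CC(C)=C | intermediate
18 | jaeschkeanadiol, (3R,3aS,4S,8aR)-6,8a-dimethyl-3-(propan-2-yl)-1,2,3,3a,4,5,8,8a-octahydroazulene-3,4-diol | O[C@H]1CC(C)=CC[C@@]2(C)CC[C@@](O)(C(C)C)[C@H]12 | intermediate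
19 | 4-methoxybenzoyl chloride | COc1ccc(C(Cl)=O)cc1 | starting material
20 | fertidin, (3R,3aS,4S,8aR)-3-hydroxy-6,8a-dimethyl-3-(propan-2-yl)-1,2,3,3a,4,5,8,8a-octahydroazulen-4-yl 4-methoxybenzoate | COc1ccc(C(=O)O[C@H]2CC(C)=CC[C@@]3(C)CC[C@@](O)(C(C)C)[C@H]23)cc1 | target

---

**Total step count:** 14
**Longest linear sequence:** 14 (fully linear; 3, 10, 12, 16 and 19 are purchased)

**Three steps most likely to fail**
1. **Step 9 (new cascade).** The risks are direct allylation of the uncyclised α-silyl radical, slow capture of the hindered tertiary radical, and erosion of α-face selectivity by the 1,3-related iPr group. Fallback (known reactions, polar construction of the quaternary centre):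
   - oxidise the ring CH2 next to the methyl-bearing alkene carbon to the 2-methylcyclopentenone (allylic oxidation);
   - run the established reductive Nishiyama–Stork radical conjugate addition (Bu3SnH) to set C5;
   - allylate C1 through the thermodynamic enolate, trans to the fused ring;
   - remove the extra carbonyl by reduction and Barton–McCombie deoxygenation, then rejoin at step 10.
2. **Step 12 (C6 configuration, retro-aldol-prone aldehyde).** Fallback: switch from chelate control to reagent control by protecting the C4–OH as its TMS ether and using Brown methallylboration with the matching Ipc2B(methallyl) antipode. If a C6 epimer still forms, oxidise to the 6-ketone after ring closure and reduce under thermodynamic (dissolving-metal or SmI2) conditions to the equatorial 6α-alcohol.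
3. **Step 13 (RCM to a trans-fused, trisubstituted cycloheptene).** Fallback: change the ring-closing bond construction by protecting the 1,3-diol of 17 as its acetonide, ozonolysing both alkenes to the aldehyde/methyl ketone, and closing C8=C9 by intramolecular McMurry coupling (TiCl3, Zn–Cu), then removing the acetonide.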